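3 questions stood before me, and together they made one decision: which initiator charge to put in, and whether to stop at 40 h.

the same everywhere: free monomer 0.20 M

| run | protic impurity | initiator | remark | time |
|---|---|---|---|---|
| dawn | 0.020 M | 3.7 mM | run made earlier |  |
| winter | 0.020 M | 6.2 mM | run made earlier |  |
| epsilon | 0.0200 M | 5.0 mM |  | 40 h |
| eta | 0.0200 M | 3.0 mM |  | 40 h |

| run | time / h | monomer in chains / % | free monomer / % |
|---|---|---|---|
| dawn | 8.00 | 63.7 | 26.4 |
| dawn | 15.0 | 79.3 | 11.4 |
| dawn | 20.0 | 82.7 | 6.9 |
| dawn | 30.0 | 86.7 | 3.3 |
| winter | 4.00 | 53.4 | 36.5 |
| winter | 10.0 | 80.5 | 10.0 |
| winter | 20.0 | 87.1 | 2.9 |
| winter | 30.0 | 88.9 | 1.3 |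

(each reading ± 0.3 percentage points)

* which of the two ends with the longer chains by the average number of monomer units in a chain (chains begun, living or dead) ("neither" if they lie within 10%) (epsilon / eta / neither)
* average number of monomer units in a chain (chains begun, living or dead) at the end, epsilon
* average number of monomer units in a chain (chains begun, living or dead) at the end, eta

- the average divides the monomer in chains by the number of chains begun, living and dead together
- steps thought possible: 2 living end -> dead end; protic impurity + free monomer -> quenched substrate; free monomer + living end -> monomer in chains + living end; free monomer + initiator -> living end + monomer in chains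
- the earlier runs do not show the number of chains; that part of a forecast is a guess

At the last readings, monomer in chains and free monomer fell short of the charge by 10.0% in dawn and 9.80% in winter. The protic impurity charged is 10.0% of the free monomer, so I read the gap as free monomer quenched one for one. That leaves 0.180 M that can enter chains in epsilon and in eta. The average asked for is the number-average degree of polymerisation, and each initiator that reacts begins one chain. So I named the full-use length, this room divided by the initiator charged: 36.0 for epsilon and 60.0 for eta.

Free monomer left over shortens the average and initiator left over lengthens it. The runs show no chain count, so the second effect stayed a guess. For the first I counted half-lives. Between the last two readings, 10.0 h apart in both runs, free monomer fell to half in dawn and to half in winter. One more such half-life from dawn's last reading gives 1.65% at 40 h, a low figure for eta, which has less initiator than dawn. With that low figure eta comes to about 58.9, a loss of 1.10, and a larger remainder of free monomer would make the loss larger. The factor of 1.67 between the two full-use lengths lies beyond the 10% margin. I would charge eta and stop at 40 h.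

The forecast named eta, with 36 (34.5 to 40) for epsilon and 59 (56 to 68) for eta, holding that “Initiator should therefore be almost entirely consumed, though this is inferred”.

    2 living end → dead end (k = 12.0 /M/h)
    protic impurity + free monomer → quenched substrate (k = 21.0 /M/h)
    free monomer + living end → monomer in chains + living end, rate k3*[living end]*[free monomer] (k = 61.0 /M/h)
    free monomer + initiator → living end + monomer in chains (k = 4.30 /M/h)

The flask gave eta, with 36.0 for epsilon and 58.2 for eta. At 40.0 h eta still held 2.7% of its free monomer and stood below its full-use length of 60.0. A neighbour of eta charged with 0.0018 M of initiator has a full-use length of 100. At 40.0 h it held 7.0% of its free monomer and stood at 92.2.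

The numbers in the tables come from a simulation on assumed constants; noise was put on by code.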